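## Retrosynthetic overview

1. The C-4 carbinol (R) is traced back to the chroman-4-one carbonyl; a catalyst-controlled asymmetric transfer hydrogenation sets it in the last step.
2. The hexasubstituted benzene ring is cut at C4a–C5 and C7–C8 ([3+3]) into a methylmalonyl C3 dielectrophile and a 2,2-dimethyl-2,3-dihydropyran-4-one bearing a 2-oxo-4-phenylbutyl arm at C-6 (C-5 and the exocyclic CH2 act as C,C-dinucleophile).
3. The dihydropyranone is cut at O1–C2 (6-endo oxa-Michael) to an open-chain enone-1,3,5-triketone. Only the central carbonyl oxygen can close a six-membered ring, so the ring oxygen is fixed next to the future acyl-bearing carbon before the arene exists.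
4. The triketone is cut by two dianion C–C bond formations to acetylacetone, benzyl chloride and methyl 3-methylbut-2-enoate.
5. Ring order: dihydropyranone ring first, then the benzene ring, both in the same flask operation; the phenyl ring is bought.

Assumption: the SMILES defines the single stereocentre (C-4 of the chroman ring, C-4'' in the natural-product numbering) as R, chroman numbering is used throughout, and methylmalonyl dichloride is bought (or made from methylmalonic acid and SOCl2).

## Route

Step 1
Reactants: 1 acetylacetone (pentane-2,4-dione); 2 benzyl chloride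
Product: 3 6-phenylhexane-2,4-dione
Conditions: LDA (2.2 equiv), THF, −78→0 °C; then 2 (1.0 equiv), 0 °C→rt; aq. HCl
Reagents that add atoms: none
Why: Hauser–Harris dianion alkylation: the 1,3-dilithio dianion of acetylacetone reacts with the benzylic halide only at its more basic terminal carbon; no stereocentre is formed.

Step 2
Reactants: 3 6-phenylhexane-2,4-dione; 4 methyl 3-methylbut-2-enoate
Product: 5 2-methyl-10-phenyldec-2-ene-4,6,8-trione
Conditions: 3 (2.0 equiv), LDA (4.1 equiv), THF, −78→0 °C; then 4 (1.0 equiv), −78→−20 °C; AcOH, −78 °C; pH 6 buffer work-up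
Reagents that add atoms: none
Why: Harris acylation (Claisen-type) of a β-diketone dianion: the second deprotonation of 3 occurs at the CH3 terminus, this carbanion adds 1,2 to the ester (the β,β-dimethyl group blocks 1,4-addition) and the second equivalent of dianion deprotonates the more acidic 1,3,5-triketone; no stereocentre is formed.

Step 3
Reactants: 5 2-methyl-10-phenyldec-2-ene-4,6,8-trione; 6 2-methylpropanedioyl dichloride (methylmalonyl dichloride)
Product: 9 5,7-dihydroxy-2,2,6-trimethyl-8-(3-phenylpropanoyl)chroman-4-one, via dihydropyranone 7 (not isolated), via acylketene 8 (not isolated)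
Conditions: TfOH (5 mol %), CH2Cl2, 0 °C, 1 h; then MgCl2 (2.5 equiv), Et3N (4.5 equiv), MeCN, 0 °C; 6 (1.1 equiv, slow addition), 0 °C→rt, 12 h; 1 M HCl work-up
Reagents that add atoms: none
Why: Proposed new method: catalytic TfOH protonates the β,β-dimethyl enone and the enol oxygen of the central carbonyl closes the only possible six-membered ring (6-endo oxa-Michael, the known acid cyclisation of unsaturated β-diketones to 2,3-dihydro-4H-pyran-4-ones) to give 7; the exocyclic CH2 and C-5 of 7 are the two ends of a vinylogous β-diketone, so C-acylation by 6 and loss of HCl give acylketene 8, whose Mg-chelated Z-enol holds the ketene next to C-5 and away from the chelated oxygens, so that C–C closure (6π-electrocyclisation of the dienylketene, equivalent to an intramolecular Claisen-type C-acylation) is favoured over lactonisation to a 4-hydroxy-2-pyrone and two enolisations give the benzene ring; the closest known reactions are the Effenberger cyclisation (C,C-diacylation of ketone enol derivatives with malonyl dichlorides), Rathke MgCl2/Et3N C-acylation and the dienylketene ring closure of the Danheiser benzannulation; no stereocentre is formed.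

Step 4
Reactants: 9 5,7-dihydroxy-2,2,6-trimethyl-8-(3-phenylpropanoyl)chroman-4-one
Product: 10 1-[(4R)-4,5,7-trihydroxy-2,2,6-trimethyl-3,4-dihydro-2H-chromen-8-yl]-3-phenylpropan-1-one (target)
Conditions: RuCl[(R,R)-TsDPEN](p-cymene) (2 mol %), HCO2H/Et3N (1.2:1, 6 equiv HCO2H), DMF, 30 °C
Reagents that add atoms: none
Why: Noyori–Ikariya asymmetric transfer hydrogenation: the cyclic aryl ketone is reduced by outer-sphere hydride transfer with CH/π control, the (R,R)-catalyst giving the (R)-carbinol as it does for 4-chromanone, while the acyclic C-8 ketone (two ortho substituents, chelated by 7-OH) is expected to stay untouched and the near-neutral formate medium avoids ionising the electron-rich benzylic alcohol.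

## Compound list

1 | acetylacetone (pentane-2,4-dione) | CC(=O)CC(C)=O | starting material
2 | benzyl chloride | ClCc1ccccc1 | starting material
3 | 6-phenylhexane-2,4-dione | CC(=O)CC(=O)CCc1ccccc1 | intermediate
4 | methyl 3-methylbut-2-enoate | COC(=O)C=C(C)C | starting material
5 | 2-methyl-10-phenyldec-2-ene-4,6,8-trione (drawn as triketo form) | CC(C)=CC(=O)CC(=O)CC(=O)CCc1ccccc1 | intermediate
6 | 2-methylpropanedioyl dichloride (methylmalonyl dichloride) | CC(C(Cl)=O)C(Cl)=O | starting material
7 | 2,2-dimethyl-6-(2-oxo-4-phenylbutyl)-2,3-dihydro-4H-pyran-4-one | CC1(C)CC(=O)C=C(CC(=O)CCc2ccccc2)O1 | intermediate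
8 | 4-(2,2-dimethyl-4-oxo-3,4-dihydro-2H-pyran-6-yl)-2-methyl-7-phenylhept-1-ene-1,3,5-trione (acylketene, drawn in keto form) | CC(=C=O)C(=O)C(C(=O)CCc1ccccc1)C1=CC(=O)CC(C)(C)O1 | intermediate
9 | 5,7-dihydroxy-2,2,6-trimethyl-8-(3-phenylpropanoyl)chroman-4-one | Cc1c(O)c(C(=O)CCc2ccccc2)c2c(c1O)C(=O)CC(C)(C)O2 | intermediate
10 | 1-[(4R)-4,5,7-trihydroxy-2,2,6-trimethyl-3,4-dihydro-2H-chromen-8-yl]-3-phenylpropan-1-one | Cc1c(O)c(C(=O)CCc2ccccc2)c2c(c1O)[C@H](O)CC(C)(C)O2 | target

## Step count and risk

Total step count: 4. Longest linear sequence: 4 (1 → 3 → 5 → 9 → 10).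

Steps most likely to fail:

Step 3 (one-flask pyranone and benzene formation). The acid pre-cyclisation can divert to a 4H-pyran-4-one by cyclodehydration, and the second acylation can close on oxygen to a 4-hydroxy-2-pyrone instead of on C-5. The fallback reverses the order of ring formation. It sets out from triketone 5: without acid pre-treatment, the open-chain magnesium chelate (MgCl2, Et3N, MeCN, 0 °C) is treated with 6. Both internal CH2 groups of 5 are true β-diketone methylenes, the classical substrates of Mg-mediated C-acylation, so double C-acylation gives the diacylphloroglucinol 1-[2,4,6-trihydroxy-3-methyl-5-(3-methylbut-2-enoyl)phenyl]-3-phenylpropan-1-one F1. Acid (MsOH, CH2Cl2, rt) then closes the pyranone ring by oxa-Michael addition. Two phenols can close, so 9 forms beside its regioisomer 5,7-dihydroxy-2,2,8-trimethyl-6-(3-phenylpropanoyl)chroman-4-one F2 and is separated by chromatography; the route is rejoined at 9.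

Step 4 (chemo- and enantioselective reduction). The chelated, electron-rich C-4 ketone may be sluggish, the C-8 ketone may compete, and the product may partly racemise by ionisation. The fallback changes to a protected substrate and a different reductant. It sets out from 9: acetylation (Ac2O, pyridine, cat. DMAP) gives 4-oxo-2,2,6-trimethyl-8-(3-phenylpropanoyl)chroman-5,7-diyl diacetate F3, in which the C-8 ketone is twisted out of conjugation between two ortho substituents and the C-4 ketone is no longer a chelated vinylogous acid. Corey–Bakshi–Shibata reduction with (S)-Me-CBS (20 mol %) and BH3·SMe2 in THF at −20 °C gives (4R)-4-hydroxy-2,2,6-trimethyl-8-(3-phenylpropanoyl)chroman-5,7-diyl diacetate F4. Methanolysis (K2CO3, MeOH, 0 °C) removes both acetates and rejoins the route at 10.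

Step 2 (triketone synthesis). The dianion may deprotonate ester 4 at the γ-position, and 5 may cyclise on work-up. The fallback replaces the Claisen-type acylation by an aldol addition and an oxidation. It sets out from 3: its dianion (LDA, THF, −78 °C) adds 1,2 to 3-methylbut-2-enal to give 7-hydroxy-9-methyl-1-phenyldec-8-ene-3,5-dione F5 (racemic; this carbinol centre is destroyed in the next operation). MnO2 (CH2Cl2, rt) oxidises the allylic alcohol to the enone and rejoins the route at 5.

## Further compounds

F1 | step 3 | 1-[2,4,6-trihydroxy-3-methyl-5-(3-methylbut-2-enoyl)phenyl]-3-phenylpropan-1-one | Cc1c(O)c(C(=O)C=C(C)C)c(O)c(C(=O)CCc2ccccc2)c1O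
F2 | step 3 | 5,7-dihydroxy-2,2,8-trimethyl-6-(3-phenylpropanoyl)chroman-4-one | Cc1c(O)c(C(=O)CCc2ccccc2)c(O)c2C(=O)CC(C)(C)Oc12
F3 | step 4 | 4-oxo-2,2,6-trimethyl-8-(3-phenylpropanoyl)chroman-5,7-diyl diacetate | Cc1c(OC(C)=O)c(C(=O)CCc2ccccc2)c2c(c1OC(C)=O)C(=O)CC(C)(C)O2
F4 | step 4 | (4R)-4-hydroxy-2,2,6-trimethyl-8-(3-phenylpropanoyl)chroman-5,7-diyl diacetate | Cc1c(OC(C)=O)c(C(=O)CCc2ccccc2)c2c(c1OC(C)=O)[C@H](O)CC(C)(C)O2
F5 | step 2 | 7-hydroxy-9-methyl-1-phenyldec-8-ene-3,5-dione (racemic) | CC(C)=CC(O)CC(=O)CC(=O)CCc1ccccc1
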